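The oxolane ring (O1, C2 aryl, C3 hydroxymethyl, C4 aroyl, C5 H2) is cut at O1–C5 and C2–C3, giving protected vanillin and a 2-aroylallyl 1,3-dipole equivalent. The key step exploits that C3 is alpha to a carboxyl-level carbon (the future CH2OH) while C5 is the beta-carbon of the C4 aryl ketone: an Evans boron aldol of a 3-aroylbut-3-enoyl oxazolidinone forms C2–C3 and sets C2 absolutely, and an iodide-relayed oxa-Michael closure in the same flask forms O1–C5; C3 and C4 then equilibrate to all-trans. The precursor is an acyclic enone imide from itaconic anhydride. Reduction, benzylic reoxidation and desilylation finish the synthesis.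

Key step: step 5

Remark: the oxolane is numbered O1, C2 (guaiacyl carbon), C3 (CH2OH carbon), C4 (aroyl carbon), C5 (OCH2) throughout; both phenols are assumed to need protection and are carried as tri(propan-2-yl)silyl (TIPS) ethers.

Step 1
Reactants: 1 4-bromo-2,6-dimethoxyphenol
Product: 2 (4-bromo-2,6-dimethoxyphenoxy)tri(propan-2-yl)silane
Conditions: TIPSCl, imidazole, DMF, rt to 40 °C
Reagents that add atoms: triisopropylsilyl chloride, CC(C)[Si](Cl)(C(C)C)C(C)C
Why: Imidazole-promoted O-silylation of the phenol; the hindered aryl TIPS ether should survive n-BuLi, Bu2BOTf, DBU, LiBH4 and MnO2 and is removable with fluoride.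

Step 2
Reactants: 3 vanillin
Product: 4 3-methoxy-4-{[tri(propan-2-yl)silyl]oxy}benzaldehyde
Conditions: TIPSCl, imidazole, DMF, rt
Reagents that add atoms: triisopropylsilyl chloride, CC(C)[Si](Cl)(C(C)C)C(C)C
Why: Imidazole-promoted O-silylation of the phenol, which masks the acidic OH for the boron aldol of step 5.

Step 3
Reactants: 5 (4S)-4-benzyl-1,3-oxazolidin-2-one; 6 itaconic anhydride
Product: 8 4-[(4S)-4-benzyl-2-oxo-1,3-oxazolidin-3-yl]-2-methylidene-4-oxobutanoic acid, via lithium oxazolidinide 7 (not isolated)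
Conditions: 5, n-BuLi, THF, −78 °C; cannulate into 6, THF, −78 °C; 1 M HCl work-up
Reagents that add atoms: none
Why: N-acylation of the lithiated oxazolidinone by ring-opening of the cyclic anhydride at its non-conjugated, CH2-flanked carbonyl (the more electrophilic one), which puts the imide on the CH2 arm and leaves the acrylic acid free; inverse addition at −78 °C is meant to outrun base-induced isomerisation to citraconic anhydride, and no stereocentre is formed.

Step 4
Reactants: 8 itaconic half-imide acid; 2 silyl-protected aryl bromide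
Product: 12 (4S)-4-benzyl-3-{3-[3,5-dimethoxy-4-(triisopropylsilyloxy)benzoyl]but-3-enoyl}-1,3-oxazolidin-2-one, via acid chloride 9 (not isolated), via aryllithium 10 (not isolated), via arylzinc chloride 11 (not isolated)
Conditions: 8, (COCl)2, cat. DMF, CH2Cl2, 0 °C to rt, evaporate; separately 2, n-BuLi, THF, −78 °C, then ZnCl2, −78 to 0 °C; combine, Pd(PPh3)4 (3 mol %), THF, 0 °C to rt
Reagents that add atoms: none
Why: Negishi acylation, in which the acid chloride adds oxidatively to zerovalent palladium and couples with the arylzinc chloride (from bromine–lithium exchange and transmetalation), a nucleophile too weak to attack the imide or the enone; no stereocentre is formed.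

Step 5
Reactants: 12 enone imide; 4 silyl-protected vanillin
Product: 18 (4S)-4-benzyl-3-{(2S,3S,4S)-4-[3,5-dimethoxy-4-(triisopropylsilyloxy)benzoyl]-2-[3-methoxy-4-(triisopropylsilyloxy)phenyl]oxolane-3-carbonyl}-1,3-oxazolidin-2-one (2,3-trans, 3,4-trans), via boron enolate 13 (not isolated), via boron aldolate 14 (not isolated), via syn aldol 15 (not isolated), via iodo ketone 16 (not isolated), via unequilibrated oxolane 17 (not isolated)
Conditions: Bu2BOTf, i-Pr2NEt, CH2Cl2, −78 to 0 °C; 4, −78 to 0 °C; then AcOH, LiI, THF, 0 to 40 °C; then DBU (excess over AcOH), rt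
Reagents that add atoms: none
Why: Proposed new method: the first half is a standard Evans boron aldol, in which the (Z)-dibutylboron enolate 13 adds to 4 through a closed Zimmerman–Traxler chair on the enolate face remote from the benzyl group and gives the (2S,3S)-syn aldol, forming C2–C3 and fixing C2 as S; the new element is closing the ring in the same flask by an iodide-relayed oxa-Michael addition, whose closest known relatives are the iodide-triggered ring-opening/aldol/cycloetherification of acylcyclopropanes (gamma-iodo aldolate to oxolane) and the hydroiodination of enones with iodide and acetic acid. Direct attack of the C2 oxygen on C5 of the 2-substituted aryl vinyl ketone would be a 5-endo-trig closure, which is stereoelectronically disfavoured for oxygen nucleophiles, so LiI/AcOH first adds HI across the enone (iodide at C5, proton at C4) and the C2 hydroxyl then displaces the primary iodide of 16 in a 5-exo-tet substitution that forms O1–C5 and returns HI. Both bonds therefore arise in one operation, and the sequence amounts to a formal (3+2) annulation of a 2-aroylallyl dipole with the aldehyde C=O. C2 is controlled by the auxiliary and is not touched again, whereas C3 (alpha to the imide) and C4 (alpha to the aryl ketone) are epimerisable and should be driven by DBU to the all-trans trisubstituted oxolane, the relative configuration of the target. The selectivity needed is imide-only enolisation and alpha- rather than gamma-attack of the dienolate; the substrate secures the first because the ketone has no enolisable alpha-hydrogen (its alpha-carbon is sp2), and the closed boron transition state secures the second. Ring-opening of 18 by beta-elimination under DBU is the microscopic reverse of the disfavoured 5-endo-trig closure and should therefore be slow.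

Step 6
Reactants: 18 oxolane keto imide
Product: 19 {(2S,3R,4S)-4-{[3,5-dimethoxy-4-(triisopropylsilyloxy)phenyl](hydroxy)methyl}-2-[3-methoxy-4-(triisopropylsilyloxy)phenyl]oxolan-3-yl}methanol, both epimers at the exocyclic carbinol carbon
Conditions: LiBH4, MeOH (1 equiv), THF, 0 °C
Reagents that add atoms: none
Why: Hydride reduction that cleaves the N-acyloxazolidinone to the C3 hydroxymethyl group and returns the auxiliary; the aryl ketone is reduced too, giving a carbinol centre as an inconsequential epimer mixture that step 7 erases, while C2, C3 and C4 are untouched.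

Step 7
Reactants: 19 diol
Product: 20 [(2S,3R,4S)-4-[3,5-dimethoxy-4-(triisopropylsilyloxy)benzoyl]-2-[3-methoxy-4-(triisopropylsilyloxy)phenyl]oxolan-3-yl]methanol
Conditions: activated MnO2 (excess), CH2Cl2, rt
Reagents that add atoms: none
Why: MnO2 oxidation of the electron-rich secondary benzylic alcohol, which should leave the primary aliphatic alcohol and the benzylic ether C–H alone; C4 keeps its configuration, which is also the thermodynamic one next to the regenerated ketone.

Step 8
Reactants: 20 bis-silyl keto alcohol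
Product: 21 [(2S,3R,4S)-4-(4-hydroxy-3,5-dimethoxybenzoyl)-2-(4-hydroxy-3-methoxyphenyl)oxolan-3-yl]methanol (target)
Conditions: TBAF, AcOH, THF, 0 °C
Reagents that add atoms: none
Why: Fluoride-mediated cleavage of both aryl silyl ethers; the acetic acid buffer keeps the medium near neutral so that the beta-alkoxy ketone and the C4 centre are not exposed to strong base, and no stereocentre is affected.

Compound list
1 | 4-bromo-2,6-dimethoxyphenol | COc1cc(Br)cc(OC)c1O | starting material
2 | (4-bromo-2,6-dimethoxyphenoxy)tri(propan-2-yl)silane | COc1cc(Br)cc(OC)c1O[Si](C(C)C)(C(C)C)C(C)C | intermediate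
3 | vanillin (4-hydroxy-3-methoxybenzaldehyde) | COc1cc(C=O)ccc1O | starting material
4 | 3-methoxy-4-{[tri(propan-2-yl)silyl]oxy}benzaldehyde | COc1cc(C=O)ccc1O[Si](C(C)C)(C(C)C)C(C)C | intermediate
5 | (4S)-4-benzyl-1,3-oxazolidin-2-one | O=C1N[C@@H](Cc2ccccc2)CO1 | starting material
6 | itaconic anhydride (3-methylideneoxolane-2,5-dione) | C=C1CC(=O)OC1=O | starting material
7 | lithium (4S)-4-benzyl-2-oxo-1,3-oxazolidin-3-ide | [Li]N1[C@@H](Cc2ccccc2)COC1=O | intermediate
8 | 4-[(4S)-4-benzyl-2-oxo-1,3-oxazolidin-3-yl]-2-methylidene-4-oxobutanoic acid | C=C(CC(=O)N1[C@@H](Cc2ccccc2)COC1=O)C(=O)O | intermediate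
9 | 4-[(4S)-4-benzyl-2-oxo-1,3-oxazolidin-3-yl]-2-methylidene-4-oxobutanoyl chloride | C=C(CC(=O)N1[C@@H](Cc2ccccc2)COC1=O)C(=O)Cl | intermediate
10 | [3,5-dimethoxy-4-(triisopropylsilyloxy)phenyl]lithium | [Li]c1cc(OC)c(O[Si](C(C)C)(C(C)C)C(C)C)c(OC)c1 | intermediate
11 | [3,5-dimethoxy-4-(triisopropylsilyloxy)phenyl]zinc chloride | Cl[Zn]c1cc(OC)c(O[Si](C(C)C)(C(C)C)C(C)C)c(OC)c1 | intermediate
12 | (4S)-4-benzyl-3-{3-[3,5-dimethoxy-4-(triisopropylsilyloxy)benzoyl]but-3-enoyl}-1,3-oxazolidin-2-one | C=C(CC(=O)N1[C@@H](Cc2ccccc2)COC1=O)C(=O)c1cc(OC)c(O[Si](C(C)C)(C(C)C)C(C)C)c(OC)c1 | intermediate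
13 | (Z)-O-dibutylboryl enolate of 12 (enolate oxygen cis to the 1-aroylvinyl group) | CCCCB(CCCC)O/C(=C\C(=C)C(=O)c1cc(OC)c(O[Si](C(C)C)(C(C)C)C(C)C)c(OC)c1)N1[C@@H](Cc2ccccc2)COC1=O | intermediate
14 | O-dibutylboryl aldolate of 15 | COc1cc([C@@H](OB(CCCC)CCCC)[C@@H](C(=O)N2[C@@H](Cc3ccccc3)COC2=O)C(=C)C(=O)c2cc(OC)c(O[Si](C(C)C)(C(C)C)C(C)C)c(OC)c2)ccc1O[Si](C(C)C)(C(C)C)C(C)C | intermediate
15 | (4S)-4-benzyl-3-[(2S,3S)-2-{3-[3,5-dimethoxy-4-(triisopropylsilyloxy)phenyl]-3-oxoprop-1-en-2-yl}-3-hydroxy-3-[3-methoxy-4-(triisopropylsilyloxy)phenyl]propanoyl]-1,3-oxazolidin-2-one (syn aldol) | COc1cc([C@@H](O)[C@@H](C(=O)N2[C@@H](Cc3ccccc3)COC2=O)C(=C)C(=O)c2cc(OC)c(O[Si](C(C)C)(C(C)C)C(C)C)c(OC)c2)ccc1O[Si](C(C)C)(C(C)C)C(C)C | intermediate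
16 | HI adduct of 15: (2S,3S)-aldol carrying a 1-aroyl-2-iodoethyl group at C2 of the propanoyl chain, both epimers at the iodomethyl-bearing carbon | COc1cc([C@@H](O)[C@@H](C(=O)N2[C@@H](Cc3ccccc3)COC2=O)C(CI)C(=O)c2cc(OC)c(O[Si](C(C)C)(C(C)C)C(C)C)c(OC)c2)ccc1O[Si](C(C)C)(C(C)C)C(C)C | intermediate
17 | (4S)-4-benzyl-3-{(2S,3S)-4-aroyl-2-aryl-oxolane-3-carbonyl}-1,3-oxazolidin-2-one before equilibration, both epimers at C4 (aroyl and aryl as in 18) | COc1cc([C@H]2OCC(C(=O)c3cc(OC)c(O[Si](C(C)C)(C(C)C)C(C)C)c(OC)c3)[C@@H]2C(=O)N2[C@@H](Cc3ccccc3)COC2=O)ccc1O[Si](C(C)C)(C(C)C)C(C)C | intermediate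
18 | (4S)-4-benzyl-3-{(2S,3S,4S)-4-[3,5-dimethoxy-4-(triisopropylsilyloxy)benzoyl]-2-[3-methoxy-4-(triisopropylsilyloxy)phenyl]oxolane-3-carbonyl}-1,3-oxazolidin-2-one | COc1cc([C@H]2OC[C@@H](C(=O)c3cc(OC)c(O[Si](C(C)C)(C(C)C)C(C)C)c(OC)c3)[C@@H]2C(=O)N2[C@@H](Cc3ccccc3)COC2=O)ccc1O[Si](C(C)C)(C(C)C)C(C)C | intermediate
19 | {(2S,3R,4S)-4-{[3,5-dimethoxy-4-(triisopropylsilyloxy)phenyl](hydroxy)methyl}-2-[3-methoxy-4-(triisopropylsilyloxy)phenyl]oxolan-3-yl}methanol, both carbinol epimers | COc1cc([C@H]2OC[C@@H](C(O)c3cc(OC)c(O[Si](C(C)C)(C(C)C)C(C)C)c(OC)c3)[C@@H]2CO)ccc1O[Si](C(C)C)(C(C)C)C(C)C | intermediate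
20 | [(2S,3R,4S)-4-[3,5-dimethoxy-4-(triisopropylsilyloxy)benzoyl]-2-[3-methoxy-4-(triisopropylsilyloxy)phenyl]oxolan-3-yl]methanol | COc1cc([C@H]2OC[C@@H](C(=O)c3cc(OC)c(O[Si](C(C)C)(C(C)C)C(C)C)c(OC)c3)[C@@H]2CO)ccc1O[Si](C(C)C)(C(C)C)C(C)C | intermediate
21 | [(2S,3R,4S)-4-(4-hydroxy-3,5-dimethoxybenzoyl)-2-(4-hydroxy-3-methoxyphenyl)oxolan-3-yl]methanol | COc1cc([C@H]2OC[C@@H](C(=O)c3cc(OC)c(O)c(OC)c3)[C@@H]2CO)ccc1O | target

Total step count: 8. Longest linear sequence: 6 steps (steps 3 to 8, from 5 and 6 to 21).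

Steps most likely to fail

1. Step 5. The aldol half is routine; the risk lies in the ring closure. Iodide addition to the enone and the 5-exo-tet displacement may be slow, and during that time the aldol can undergo retro-aldol cleavage, the exocyclic C4=C5 double bond can migrate into conjugation with the imide, or the imide carbonyl oxygen can displace the iodide with loss of the auxiliary. The fallback uses known reactions and sets out from 12 and 4. The Evans aldol is run alone with a buffered work-up and the syn aldol 15 is isolated. Nucleophilic (Weitz–Scheffer) epoxidation of its enone (t-BuOOH, DBU, toluene, 0 °C) should give the epoxy ketone F1 as a mixture at the oxirane carbon. The C2 hydroxyl then opens the oxirane at its CH2 terminus in a 5-exo-tet etherification (spontaneously or with cat. camphorsulfonic acid, CH2Cl2) to give the 4-hydroxy oxolane F2. Reductive cleavage of the tertiary alpha-hydroxy group of the aryl ketone with SmI2 (THF–MeOH, −78 °C) and protonation of the samarium enolate should give 18 together with its C4 epimer F3, which DBU converts into 18. The route is rejoined at 18.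

2. Step 3. The lithiated oxazolidinone may act as a base, isomerising itaconic anhydride to citraconic anhydride, or may attack the conjugated carbonyl, so that the wrong half-imide or mixtures result. The fallback replaces steps 3 and 4 and sets out from 2. Magnesium insertion (Mg, THF) gives the arylmagnesium bromide F4, which opens succinic anhydride (THF, −78 °C to rt) to the keto acid F5. Mixed-anhydride coupling with 5 (pivaloyl chloride, Et3N, LiCl, THF) gives the keto imide F6. Mannich-type alpha-methylenation of the ketone (paraformaldehyde, i-Pr2NH·CF3CO2H, THF, reflux) then gives 12, where the route is rejoined.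

3. Step 7. The oxidation may stall on the hindered carbinol or fail to discriminate, attacking the primary alcohol or the benzylic ether position of the oxolane. The fallback avoids reducing the ketone at all and sets out from 18, bypassing steps 6 and 7. Lithium ethanethiolate (EtSH, n-BuLi, THF, 0 °C) converts the imide into the thioester F7 and releases the auxiliary. Fukuyama reduction (Et3SiH, Pd/C, acetone, rt) gives the aldehyde F8. Chemoselective reduction of the aldehyde in the presence of the aryl ketone (NaBH(OAc)3, or NaBH4 in MeOH at −78 °C) gives 20, where the route is rejoined.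

Further compounds
F1 | step 5 | epoxide of 15: oxirane across the former C4=C5 bond (2-aroyl-oxiran-2-yl group on the aldol alpha-carbon), both epimers at the oxirane carbon | COc1cc([C@@H](O)[C@@H](C(=O)N2[C@@H](Cc3ccccc3)COC2=O)C2(CO2)C(=O)c2cc(OC)c(O[Si](C(C)C)(C(C)C)C(C)C)c(OC)c2)ccc1O[Si](C(C)C)(C(C)C)C(C)C
F2 | step 5 | 4-hydroxy analogue of 18 (tertiary alcohol at C4 of the oxolane), both epimers at C4 | COc1cc([C@H]2OCC(O)(C(=O)c3cc(OC)c(O[Si](C(C)C)(C(C)C)C(C)C)c(OC)c3)[C@@H]2C(=O)N2[C@@H](Cc3ccccc3)COC2=O)ccc1O[Si](C(C)C)(C(C)C)C(C)C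
F3 | step 5 | C4 epimer of 18, (2S,3S,4R) | COc1cc([C@H]2OC[C@H](C(=O)c3cc(OC)c(O[Si](C(C)C)(C(C)C)C(C)C)c(OC)c3)[C@@H]2C(=O)N2[C@@H](Cc3ccccc3)COC2=O)ccc1O[Si](C(C)C)(C(C)C)C(C)C
F4 | step 3 | [3,5-dimethoxy-4-(triisopropylsilyloxy)phenyl]magnesium bromide | Br[Mg]c1cc(OC)c(O[Si](C(C)C)(C(C)C)C(C)C)c(OC)c1
F5 | step 3 | 4-[3,5-dimethoxy-4-(triisopropylsilyloxy)phenyl]-4-oxobutanoic acid | COc1cc(C(=O)CCC(=O)O)cc(OC)c1O[Si](C(C)C)(C(C)C)C(C)C
F6 | step 3 | (4S)-4-benzyl-3-{4-[3,5-dimethoxy-4-(triisopropylsilyloxy)phenyl]-4-oxobutanoyl}-1,3-oxazolidin-2-one | COc1cc(C(=O)CCC(=O)N2[C@@H](Cc3ccccc3)COC2=O)cc(OC)c1O[Si](C(C)C)(C(C)C)C(C)C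
F7 | step 7 | S-ethyl (2S,3S,4S)-4-[3,5-dimethoxy-4-(triisopropylsilyloxy)benzoyl]-2-[3-methoxy-4-(triisopropylsilyloxy)phenyl]oxolane-3-carbothioate | COc1cc([C@H]2OC[C@@H](C(=O)c3cc(OC)c(O[Si](C(C)C)(C(C)C)C(C)C)c(OC)c3)[C@@H]2C(=O)SCC)ccc1O[Si](C(C)C)(C(C)C)C(C)C
F8 | step 7 | (2S,3S,4S)-4-[3,5-dimethoxy-4-(triisopropylsilyloxy)benzoyl]-2-[3-methoxy-4-(triisopropylsilyloxy)phenyl]oxolane-3-carbaldehyde | COc1cc([C@H]2OC[C@@H](C(=O)c3cc(OC)c(O[Si](C(C)C)(C(C)C)C(C)C)c(OC)c3)[C@@H]2C=O)ccc1O[Si](C(C)C)(C(C)C)C(C)C
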